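**Plan**
- Feature: in ring A the C2 OH and the C4 OMe are meta across the unsubstituted C3, with the ester carbon on C1 and the propyl group on C6 next to each other. This is the pattern that a vinylketene and an alkoxyalkyne assemble into a phenol.
- Retrosynthesis: ring A is opened at C1–C2, C2–C3 and C4–C5 (vinylketene plus methoxyethyne). C5–C6 is traced through a Wolff 1,2-shift to a vinyl diazomethyl ketone, and the diazo group to an acetyl CH3. The depside C(=O)–O bond leads to methyl atrarate, and C1–C6 to an aldol condensation of hexan-2-one with glyoxylic acid.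
- Forward: the C8 keto acid is made first, esterified onto the 4-OH of the intact ring B, given its diazo group, and ring A is closed last, which delivers the target without protecting groups.
- Stereochemistry: the target has no stereocentre. The only stereo element on the way is the (E)-alkene of the keto acid, set under thermodynamic control in step 1 and carried into the key step.

Key step: step 5

Remark: the hydrogen-bonded 2-OH of ring B is carried free throughout, as it is the least reactive oxygen of every intermediate; methoxyethyne, a gas near room temperature, is made fresh in step 4.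

**Route**

Step 1
Reactants: 1 hexan-2-one; 2 glyoxylic acid monohydrate
Product: 3 (2E)-3-acetylhex-2-enoic acid
Conditions: 85% H3PO4, 80 °C (1 in excess)
Reagents that add atoms: none
Why: Acid-catalysed crossed aldol condensation, in which the ketone reacts through its more substituted enol so that C3 of hexan-2-one attacks the aldehyde carbon, and dehydration under equilibrating conditions should give the open-chain (E)-acid with acetyl and carboxyl trans, the isomer that cannot close to a hydroxybutenolide.

Step 2
Reactants: 3 (2E)-3-acetylhex-2-enoic acid; 4 methyl 2,4-dihydroxy-3,6-dimethylbenzoate (methyl atrarate)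
Product: 5 3-hydroxy-4-(methoxycarbonyl)-2,5-dimethylphenyl (2E)-3-acetylhex-2-enoate
Conditions: DCC, DMAP (cat.), CH2Cl2, 0 °C to rt
Reagents that add atoms: none
Why: Steglich esterification, selective for the 4-OH because the 2-OH is hydrogen-bonded to the ester carbonyl and flanked by the C3 methyl group, the same selectivity on which depside couplings of this phenol rely.

Step 3
Reactants: 5 3-hydroxy-4-(methoxycarbonyl)-2,5-dimethylphenyl (2E)-3-acetylhex-2-enoate
Product: 7 3-hydroxy-4-(methoxycarbonyl)-2,5-dimethylphenyl (2E)-3-(2-diazoacetyl)hex-2-enoate, via trifluoroacetyl diketone 6 (not isolated)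
Conditions: LiN(SiMe3)2 (2.2 equiv), THF, −78 °C; CF3CO2CH2CF3, −78 °C; aq. HCl; then MsN3, Et3N, H2O, MeCN, rt
Reagents that add atoms: methanesulfonyl azide, CS(=O)(=O)N=[N+]=[N-]; 2,2,2-trifluoroethyl trifluoroacetate, O=C(OCC(F)(F)F)C(F)(F)F (its acyl group is held only in 6)
Why: Detrifluoroacetylative diazo transfer, in which the first equivalent of base parks the phenol as its lithium phenoxide, the second forms the kinetic enolate at the only enolisable ketone position (the acetyl CH3), Claisen trifluoroacetylation activates that carbon, and the sulfonyl azide delivers N2 while the trifluoroacetyl group leaves as the N-acyl sulfonamide, so that no diazomethane ever meets the dipolarophilic ene-dicarbonyl and the (E)-alkene keeps the enolate away from the aryl ester.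

Step 4
Reactants: 8 2-chloro-1,1-dimethoxyethane (chloroacetaldehyde dimethyl acetal)
Product: 10 methoxyethyne, via sodium methoxyethynide 9 (not isolated)
Conditions: NaNH2 (3 equiv), liq. NH3, −33 °C; then sat. aq. NaCl, −20 °C; distilled into cold ClCH2CH2Cl
Reagents that add atoms: sodium amide, [Na+].[NH2-] (sodium is held only in 9)
Why: Twofold base-induced β-elimination (loss of HCl, then of methanol) of the chloroacetal, the standard preparation of alkoxyacetylenes, with the excess amide holding the ynol ether as its acetylide until the cold aqueous quench.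

Step 5
Reactants: 7 3-hydroxy-4-(methoxycarbonyl)-2,5-dimethylphenyl (2E)-3-(2-diazoacetyl)hex-2-enoate; 10 methoxyethyne
Product: 15 peruvinide A [3-hydroxy-4-(methoxycarbonyl)-2,5-dimethylphenyl 2-hydroxy-4-methoxy-6-propylbenzoate], via vinylketene 11 (not isolated), via methoxycyclobutenone 12 (not isolated), via dienylketene 13 (not isolated), via cyclohexadienone 14 (not isolated)
Conditions: 10 (5 equiv), hν (365 nm LED), ClCH2CH2Cl, 10 °C, sealed tube; then 80 °C
Reagents that add atoms: none
Why: Light expels N2 from 7 and the alkenyl group migrates from the carbonyl carbon to the diazo carbon (photochemical Wolff rearrangement, which turns the old C6–C(O) bond into C5–C6 with the alkene geometry retained) to give vinylketene 11, whose carbonyl carbon is attacked by the nucleophilic CH terminus of methoxyethyne in a (2+2) cycloaddition that forms C2–C3 and C4–C5 and gives cyclobutenone 12; on warming, 12 opens by 4-electron electrocyclic cleavage of its C2–C5 bond to dienylketene 13, which forms C1–C2 by 6-electron electrocyclisation to dienone 14, and 14 enolises to the phenol 15. The closest known reaction type is the Danheiser benzannulation in its diazo ketone form, in which a photochemically generated vinylketene is combined with an alkoxy- or siloxyalkyne. Ring A is closed by the thermal disrotatory 6-electron electrocyclisation of 13, the ketene carbon bonding to the ester-bearing alkene carbon, while the four-membered ring of 12 is only a relay that is made by cycloaddition and opened again. No stereocentre survives, since the sp3 carbons of 12 and 14 are racemic and are erased by ring opening and by aromatisation. The step needs the alkyne CH, not the alkyne C–OMe, to bond to the ketene carbonyl carbon so that OMe ends on C4 meta to the C2 OH, and the matched polarisation of the ynol ether (electron-rich CH terminus) and of the ketene (electrophilic central carbon) secures this. It also needs the ketenes to be consumed by the alkyne and by ring closure instead of by oxygen nucleophiles, which is secured by the (E)-alkene (H, not the ester, inside the closing triene, and the ester carbonyl held away from the ketene so that no 2-pyranone can form), by the excess of 10, by the low nucleophilicity of the hydrogen-bonded phenols, and by 365 nm light that the aryl ester and salicylate chromophores do not absorb.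

**Compound list**

1 | hexan-2-one | CCCCC(C)=O | starting material
2 | glyoxylic acid monohydrate (2,2-dihydroxyacetic acid) | OC(O)C(=O)O | starting material
3 | (2E)-3-acetylhex-2-enoic acid | CCC/C(C(C)=O)=C\C(=O)O | intermediate
4 | methyl 2,4-dihydroxy-3,6-dimethylbenzoate (methyl atrarate) | COC(=O)c1c(C)cc(O)c(C)c1O | starting material
5 | 3-hydroxy-4-(methoxycarbonyl)-2,5-dimethylphenyl (2E)-3-acetylhex-2-enoate | CCC/C(C(C)=O)=C\C(=O)Oc1cc(C)c(C(=O)OC)c(O)c1C | intermediate
6 | 3-hydroxy-4-(methoxycarbonyl)-2,5-dimethylphenyl (2E)-3-(4,4,4-trifluoro-3-oxobutanoyl)hex-2-enoate (trifluoroacetyl diketone, not isolated) | CCC/C(C(=O)CC(=O)C(F)(F)F)=C\C(=O)Oc1cc(C)c(C(=O)OC)c(O)c1C | intermediate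
7 | 3-hydroxy-4-(methoxycarbonyl)-2,5-dimethylphenyl (2E)-3-(2-diazoacetyl)hex-2-enoate | CCC/C(C(=O)C=[N+]=[N-])=C\C(=O)Oc1cc(C)c(C(=O)OC)c(O)c1C | intermediate
8 | 2-chloro-1,1-dimethoxyethane (chloroacetaldehyde dimethyl acetal) | COC(CCl)OC | starting material
9 | sodium methoxyethynide (not isolated) | [Na+].[C-]#COC | intermediate
10 | methoxyethyne | C#COC | intermediate
11 | 3-hydroxy-4-(methoxycarbonyl)-2,5-dimethylphenyl (2E)-3-(2-oxoethenyl)hex-2-enoate (vinylketene, not isolated) | CCC/C(C=C=O)=C\C(=O)Oc1cc(C)c(C(=O)OC)c(O)c1C | intermediate
12 | 3-hydroxy-4-(methoxycarbonyl)-2,5-dimethylphenyl (2E)-3-(2-methoxy-4-oxocyclobut-2-en-1-yl)hex-2-enoate (racemic, not isolated) | CCC/C(C1C(=O)C=C1OC)=C\C(=O)Oc1cc(C)c(C(=O)OC)c(O)c1C | intermediate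
13 | 3-hydroxy-4-(methoxycarbonyl)-2,5-dimethylphenyl (2E,4E)-5-methoxy-7-oxo-3-propylhepta-2,4,6-trienoate (dienylketene, not isolated) | O=C=C/C(OC)=C\C(CCC)=C\C(=O)Oc1cc(C)c(C(=O)OC)c(O)c1C | intermediate
14 | 3-hydroxy-4-(methoxycarbonyl)-2,5-dimethylphenyl 4-methoxy-2-oxo-6-propylcyclohexa-3,5-diene-1-carboxylate (racemic, not isolated) | CCCC1=CC(OC)=CC(=O)C1C(=O)Oc1cc(C)c(C(=O)OC)c(O)c1C | intermediate
15 | peruvinide A, 3-hydroxy-4-(methoxycarbonyl)-2,5-dimethylphenyl 2-hydroxy-4-methoxy-6-propylbenzoate | CCCc1cc(OC)cc(O)c1C(=O)Oc1cc(C)c(C(=O)OC)c(O)c1C | target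

**Step count**

Total step count: 5. Longest linear sequence: 4 steps (steps 1, 2, 3 and 5 from hexan-2-one); step 4 is a one-step side branch.

**Steps most likely to fail**

Step 5. The ketenes may be lost to capture by phenolic OH groups or to oligomerisation before the alkyne adds. The aryl ester may suffer photo-Fries cleavage if shorter wavelengths reach it, and the cyclobutenone may open incompletely in the thermal stage. The fallback sets out from 3 and comes back at 15, and builds ring A on a simple ester before the depside bond exists. Acid 3 is O-benzylated (BnBr, K2CO3, DMF) to benzyl (2E)-3-acetylhex-2-enoate F1, which the diazo transfer of step 3 converts into benzyl (2E)-3-(2-diazoacetyl)hex-2-enoate F2. Benzannulation of F2 with 10 under the conditions of step 5 should give benzyl 2-hydroxy-4-methoxy-6-propylbenzoate F3. Hydrogenolysis (H2, Pd/C, EtOAc) frees 2-hydroxy-4-methoxy-6-propylbenzoic acid F4, and F4 is joined to the 4-OH of 4 through its mixed anhydride with trifluoroacetic anhydride (toluene, rt), the classical depside coupling, to give 15.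

Step 3. Under the strong base the ketone enolate may add to the ene-dicarbonyl or to the aryl ester of a second molecule, and the aryl ester may be partly cleaved in the aqueous amine stage. The fallback sets out from 5 and comes back at 7, and avoids strong base altogether. Soft enolisation of 5 with Me3SiOTf and Et3N (CH2Cl2, 0 °C) should give 4-(methoxycarbonyl)-2,5-dimethyl-3-[(trimethylsilyl)oxy]phenyl (2E)-3-{1-[(trimethylsilyl)oxy]ethenyl}hex-2-enoate F5. Bromination of the silyl enol ether with N-bromosuccinimide (THF, −78 °C) and aqueous work-up, which also frees the phenol, gives 3-hydroxy-4-(methoxycarbonyl)-2,5-dimethylphenyl (2E)-3-(2-bromoacetyl)hex-2-enoate F6. Treatment of F6 with N,N'-ditosylhydrazine and DBU (THF, 0 °C) alkylates the hydrazine and expels two sulfinate ions to give 7.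

Step 1. The condensation may take place partly on the methyl side of the ketone, and the acid may isomerise to the (Z)-form and close to the cyclic hydroxybutenolide. The fallback sets out from 2 and comes back at 3, and fixes both regiochemistry and geometry by a Wittig reaction. Butylidenetriphenylphosphorane, made from commercial butyltriphenylphosphonium bromide and NaN(SiMe3)2, is acetylated with half an equivalent of acetyl chloride (transylidation) to the stabilised ylide 3-(triphenylphosphoranylidene)hexan-2-one F7. Reaction of F7 with 2 in CH2Cl2 should give 3, the stabilised ylide placing the carboxyl group trans to the acetyl group.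

**Further compounds**

F1 | step 5 | benzyl (2E)-3-acetylhex-2-enoate | CCC/C(C(C)=O)=C\C(=O)OCc1ccccc1
F2 | step 5 | benzyl (2E)-3-(2-diazoacetyl)hex-2-enoate | CCC/C(C(=O)C=[N+]=[N-])=C\C(=O)OCc1ccccc1
F3 | step 5 | benzyl 2-hydroxy-4-methoxy-6-propylbenzoate | CCCc1cc(OC)cc(O)c1C(=O)OCc1ccccc1
F4 | step 5 | 2-hydroxy-4-methoxy-6-propylbenzoic acid | CCCc1cc(OC)cc(O)c1C(=O)O
F5 | step 3 | 4-(methoxycarbonyl)-2,5-dimethyl-3-[(trimethylsilyl)oxy]phenyl (2E)-3-{1-[(trimethylsilyl)oxy]ethenyl}hex-2-enoate | CCC/C(C(=C)O[Si](C)(C)C)=C\C(=O)Oc1cc(C)c(C(=O)OC)c(O[Si](C)(C)C)c1C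
F6 | step 3 | 3-hydroxy-4-(methoxycarbonyl)-2,5-dimethylphenyl (2E)-3-(2-bromoacetyl)hex-2-enoate | CCC/C(C(=O)CBr)=C\C(=O)Oc1cc(C)c(C(=O)OC)c(O)c1C
F7 | step 1 | 3-(triphenylphosphoranylidene)hexan-2-one | CCCC(C(C)=O)=P(c1ccccc1)(c1ccccc1)c1ccccc1
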